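The dihydropyran ring of the chromane (O–C10–C1–C1′–two arene carbons; germacrane labels, C1′ = benzylic carbon) is read as the formal [4+2] adduct of an aryloxocarbenium ion (arene C=C–O+=C10) and the C1=C1′ alkene. Because C10–C1 is also a bond of the ten-membered carbocycle, one acid-catalysed cascade on an acyclic aryl enol ether should close both rings: the terminus C1 of a 1,3-diene attacks C10 (macrocyclisation) and the arene ortho carbon traps the allyl cation at C1′. The precursor is a linear chain built from (R)-α-terpineol, in which the ring alkene C4=C5 is masked as an enoate and the isobutyl group as a 2-methylprop-1-enyl group.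

Key step: step 9

Remark: C1–C10 are the ring carbons, C11 the carbinol carbon, C14 the methyl on C10, C15 the carbon on C4; the target is read as trans-fused at C1–C10 with C3 and C6 cis on C4=C5, and (R)-(+)-α-terpineol of high enantiomeric purity is taken as commercial.

Step 1
Reactants: 1 (R)-α-terpineol
Product: 2 (R)-α-terpineol triethylsilyl ether
Conditions: Et3SiOTf, 2,6-lutidine, CH2Cl2, −78 → 0 °C
Reagents that add atoms: triethylsilyl triflate, CC[Si](CC)(CC)OS(=O)(=O)C(F)(F)F
Why: Silyl ether protection of the tertiary alcohol with the reactive silyl triflate should mask the hydroxyl, which would otherwise form lactols after step 2 and intercept the cation of step 9; the stereocentre (future C7) comes from the chiral pool and is not touched.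

Step 2
Reactants: 2 (R)-α-terpineol triethylsilyl ether
Product: 4 (3R)-6-oxo-3-[2-(triethylsilyloxy)propan-2-yl]heptanal, via secondary ozonide 3 (not isolated)
Conditions: O3, CH2Cl2, −78 °C; then Me2S, −78 → 23 °C
Reagents that add atoms: ozone, [O-][O+]=O
Why: Ozonolysis of the only C=C bond with reductive work-up should unveil C5 as an aldehyde and C10 as a methyl ketone that already carries C14, without touching the stereocentre.

Step 3
Reactants: 5 4-bromobut-1-yne; 6 1-bromo-2-methylprop-1-ene
Product: 8 (3E)-1-bromo-6-methylhepta-3,5-diene, via alkenylzirconocene chloride 7 (not isolated)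
Conditions: Cp2Zr(H)Cl, THF, 23 °C; then 6, Pd(PPh3)4 (5 mol %), 23 → 40 °C
Reagents that add atoms: none
Why: Syn-hydrozirconation of the terminal alkyne fixes the (E)-alkene and the alkenylzirconium species should couple with the alkenyl bromide under palladium catalysis (Negishi-type cross-coupling), the primary alkyl bromide staying inert.

Step 4
Reactants: 9 trimethyl phosphonoacetate; 8 (3E)-1-bromo-6-methylhepta-3,5-diene
Product: 11 methyl (5E)-2-(dimethoxyphosphoryl)-8-methylnona-5,7-dienoate, via sodium enolate 10 (not isolated)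
Conditions: NaH, DMF, 0 °C; then 8, 50 °C
Reagents that add atoms: none
Why: SN2 C-alkylation of the stabilised phosphonoacetate anion by the primary bromide should give the α-substituted phosphonate; its new stereocentre is racemic and is destroyed in step 5.

Step 5
Reactants: 11 methyl (5E)-2-(dimethoxyphosphoryl)-8-methylnona-5,7-dienoate; 4 (3R)-6-oxo-3-[2-(triethylsilyloxy)propan-2-yl]heptanal
Product: 13 keto enoate methyl (2E,5E)-8-methyl-2-[(3R)-6-oxo-3-[2-(triethylsilyloxy)propan-2-yl]heptylidene]nona-5,7-dienoate, via sodium phosphonate carbanion 12 (not isolated)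
Conditions: NaH, THF, 0 °C; then 4, −20 → 0 °C
Reagents that add atoms: none
Why: The Horner–Wadsworth–Emmons olefination should be selective for the aldehyde over the methyl ketone and give the (E)-enoate (ester trans to C6), which places C3 and C6 cis on C4=C5 as in the target.

Step 6
Reactants: 13 keto enoate
Product: 15 enol triflate methyl (2E,5E)-8-methyl-2-[(3R)-3-[2-(triethylsilyloxy)propan-2-yl]-6-(trifluoromethylsulfonyloxy)hept-6-enylidene]nona-5,7-dienoate, via potassium enolate 14 (not isolated)
Conditions: KN(SiMe3)2, THF, −78 °C; then PhNTf2, −78 → −20 °C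
Reagents that add atoms: N-phenylbis(trifluoromethanesulfonimide), O=S(=O)(N(c1ccccc1)S(=O)(=O)C(F)(F)F)C(F)(F)F
Why: Kinetic deprotonation of the methyl ketone at C14 and O-sulfonylation (enol triflate formation) should give the terminal enol triflate; an internal isomer would lead to the same oxocarbenium ion in step 9.

Step 7
Reactants: 16 phloroglucinol
Product: 17 3,5-bis(triisopropylsilyloxy)phenol
Conditions: i-Pr3SiCl (2 equiv), imidazole, DMF, 0 → 23 °C
Reagents that add atoms: chlorotriisopropylsilane, CC(C)[Si](Cl)(C(C)C)C(C)C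
Why: Statistical silyl ether formation on the symmetric triol should give the bis-silyl ether, separable from the mono- and tris-silyl ethers, with one phenol left free for step 8.

Step 8
Reactants: 15 enol triflate; 17 3,5-bis(triisopropylsilyloxy)phenol
Product: 18 aryl enol ether methyl (2E,5E)-2-[(3R)-6-[3,5-bis(triisopropylsilyloxy)phenoxy]-3-[2-(triethylsilyloxy)propan-2-yl]hept-6-enylidene]-8-methylnona-5,7-dienoate
Conditions: Pd2(dba)3 (2.5 mol %), 2-(di-tert-butylphosphino)biphenyl (7.5 mol %), K3PO4, toluene, 80 °C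
Reagents that add atoms: none
Why: Palladium-catalysed C–O cross-coupling of an enol triflate with a phenol (Buchwald–Hartwig-type etherification) should install the O–C10 bond as an aryl enol ether, the mild phosphate base sparing the enoate and the silyl ethers.

Step 9
Reactants: 18 aryl enol ether
Product: 21 tricyclic ester (1S,7R,10R,1′S; chromane trans-fused at C10–C1 to the cyclodecene; CO2Me on C4; 2-methylprop-1-enyl on C1′), via aryloxocarbenium ion 19 (not isolated), via macrocyclic allyl cation 20 (not isolated)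
Conditions: Tf2NH (10 mol %), 4 Å molecular sieves, CH2Cl2 (0.001 M, slow addition of 18), −40 → −10 °C; then Et3N
Reagents that add atoms: none
Why: Proposed new method: protonation of the enol ether at C14 gives the aryloxocarbenium ion 19, whose carbon C10 is attacked by the diene terminus C1 to give the allyl cation 20, which the arene ortho carbon traps at C1′ with loss of a proton, so the acid is catalytic and the step is an isomerisation. The closest known reaction type is the intermolecular oxa-Povarov reaction (formal [4+2] cycloaddition of cationic aryl 2-oxadienes with alkenes and 1,3-dienes to give chromanes), here run intramolecularly with a ketone-derived ion and an eight-atom tether. The ten-membered carbocycle closes by a 10-exo-trig attack on the oxocarbenium carbon and the dihydropyran ring by a 6-exo-trig Friedel–Crafts attack on the allyl cation. C10 and C1 are set together in the macrocyclisation, where the tether should span the new bond diequatorially (C9 and C2 anti, trans fusion) on the face chosen by the C7 stereocentre, whose bulky silyloxypropyl group should sit pseudo-equatorially on the folded chain, and C1′ is set in the ring closure with the alkenyl group pseudo-equatorial, trans to C2. The step needs chemoselectivity for the diene over C4=C5, secured by the ester that makes that alkene electron-poor, and regioselectivity for bonding at C1 instead of C1′, secured by the diene, which can only give the tertiary allyl cation. High dilution and the cis relation of C3 and C6 in the enoate, a turn element, should favour ring closure over oligomerisation.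

Step 10
Reactants: 21 tricyclic ester
Product: 22 tricyclic ester with 2-methylpropyl on C1′ (1S,7R,10R,1′S)
Conditions: Mn(dpm)3 (10 mol %; dpm = dipivaloylmethanate), PhSiH3, t-BuOOH, i-PrOH/CH2Cl2, 22 °C
Reagents that add atoms: none
Why: Metal-hydride hydrogen-atom-transfer hydrogenation should reduce the electron-rich trisubstituted side-chain alkene through its tertiary radical, while the hindered, electron-poor enoate is a poor hydrogen-atom acceptor and should remain; no stereocentre is formed.

Step 11
Reactants: 22 tricyclic ester with 2-methylpropyl on C1′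
Product: 23 allylic alcohol (C15 = CH2OH on C4)
Conditions: i-Bu2AlH, CH2Cl2, −78 °C; aqueous potassium sodium tartrate
Reagents that add atoms: none
Why: 1,2-Reduction of the α,β-unsaturated ester by the aluminium hydride at low temperature should give the allylic alcohol without change of the alkene geometry or loss of silyl ethers.

Step 12
Reactants: 23 allylic alcohol
Product: 25 silyl-protected chromane with C15 = CH3 (C3 and C6 cis on C4=C5), via allylic mesylate 24 (not isolated)
Conditions: MsCl, Et3N, CH2Cl2, −30 °C; then LiEt3BH, THF, −30 → 0 °C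
Reagents that add atoms: none
Why: Sulfonylation of the only free hydroxyl and SN2 hydride displacement of the primary allylic mesylate (deoxygenation by sulfonate reduction) should turn C15 into the methyl group with the alkene position and geometry retained.

Step 13
Reactants: 25 silyl-protected chromane
Product: 26 chromane-5,7-diol with the C11 triethylsilyl ether kept
Conditions: Bu4NF (2.2 equiv), AcOH (2.2 equiv), THF, 0 °C
Reagents that add atoms: none
Why: Fluoride cleaves aryl silyl ethers much faster than a hindered tertiary alkyl silyl ether (selective desilylation), so both phenols should be freed while the tertiary alcohol stays masked for step 14.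

Step 14
Reactants: 26 chromane-5,7-diol
Product: 29 target CNP0570248.1, via bis-iminium salt 27 (not isolated), via triethylsilyl ether of the target 28 (not isolated)
Conditions: POCl3, DMF, MeCN, 0 → 40 °C; then 1 M HCl, THF, 23 °C
Reagents that add atoms: N,N-dimethylformamide, CN(C)C=O; water, O
Why: Vilsmeier–Haack formylation should occur twice, at the only two free and strongly activated arene positions, and the acidic aqueous work-up should hydrolyse both iminium groups and the triethylsilyl ether to give the target.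

Compound list
1 | (R)-(+)-α-terpineol, 2-[(1R)-4-methylcyclohex-3-en-1-yl]propan-2-ol | CC1=CC[C@H](C(C)(C)O)CC1 | starting material
2 | triethylsilyl ether of 1 | CC1=CC[C@H](C(C)(C)O[Si](CC)(CC)CC)CC1 | intermediate
3 | secondary ozonide (1,2,4-trioxolane across the former C=C) of 2, mixture at the ozonide carbons | CC12CC[C@@H](C(C)(C)O[Si](CC)(CC)CC)CC(OO1)O2 | intermediate
4 | (3R)-6-oxo-3-[2-(triethylsilyloxy)propan-2-yl]heptanal (C5 aldehyde, C7 stereocentre, C10 ketone) | O=CC[C@H](C(C)(C)O[Si](CC)(CC)CC)CCC(C)=O | intermediate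
5 | 4-bromobut-1-yne | C#CCCBr | starting material
6 | 1-bromo-2-methylprop-1-ene | CC(C)=CBr | starting material
7 | chlorobis(cyclopentadienyl)[(1E)-4-bromobut-1-en-1-yl]zirconium | Cl[Zr](/C=C/CCBr)(C1C=CC=C1)C1C=CC=C1 | intermediate
8 | (3E)-1-bromo-6-methylhepta-3,5-diene | BrCC/C=C/C=C(C)C | intermediate
9 | trimethyl phosphonoacetate | COC(=O)CP(=O)(OC)OC | starting material
10 | sodium enolate of trimethyl phosphonoacetate | [Na+].COC([O-])=CP(=O)(OC)OC | intermediate
11 | methyl (5E)-2-(dimethoxyphosphoryl)-8-methylnona-5,7-dienoate, racemic at C2 | COC(=O)C(CC/C=C/C=C(C)C)P(=O)(OC)OC | intermediate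
12 | sodium salt (phosphonate-stabilised carbanion) of 11 | [Na+].COC([O-])=C(CC/C=C/C=C(C)C)P(=O)(OC)OC | intermediate
13 | methyl (2E,5E)-8-methyl-2-[(3R)-6-oxo-3-[2-(triethylsilyloxy)propan-2-yl]heptylidene]nona-5,7-dienoate | COC(=O)/C(CC/C=C/C=C(C)C)=C/C[C@H](C(C)(C)O[Si](CC)(CC)CC)CCC(C)=O | intermediate
14 | potassium enolate of 13 (O–C10=C14) | COC(=O)/C(CC/C=C/C=C(C)C)=C/C[C@H](C(C)(C)O[Si](CC)(CC)CC)CCC(=C)[O-].[K+] | intermediate
15 | methyl (2E,5E)-8-methyl-2-[(3R)-3-[2-(triethylsilyloxy)propan-2-yl]-6-(trifluoromethylsulfonyloxy)hept-6-enylidene]nona-5,7-dienoate | COC(=O)/C(CC/C=C/C=C(C)C)=C/C[C@H](C(C)(C)O[Si](CC)(CC)CC)CCC(=C)OS(=O)(=O)C(F)(F)F | intermediate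
16 | phloroglucinol (benzene-1,3,5-triol) | Oc1cc(O)cc(O)c1 | starting material
17 | 3,5-bis(triisopropylsilyloxy)phenol | Oc1cc(O[Si](C(C)C)(C(C)C)C(C)C)cc(O[Si](C(C)C)(C(C)C)C(C)C)c1 | intermediate
18 | methyl (2E,5E)-2-[(3R)-6-[3,5-bis(triisopropylsilyloxy)phenoxy]-3-[2-(triethylsilyloxy)propan-2-yl]hept-6-enylidene]-8-methylnona-5,7-dienoate | COC(=O)/C(CC/C=C/C=C(C)C)=C/C[C@H](C(C)(C)O[Si](CC)(CC)CC)CCC(=C)Oc1cc(O[Si](C(C)C)(C(C)C)C(C)C)cc(O[Si](C(C)C)(C(C)C)C(C)C)c1 | intermediate
19 | aryloxocarbenium bis(trifluoromethylsulfonyl)imide from C14-protonation of 18 (cation at C10) | COC(=O)/C(CC/C=C/C=C(C)C)=C/C[C@H](C(C)(C)O[Si](CC)(CC)CC)CCC(C)=[O+]c1cc(O[Si](C(C)C)(C(C)C)C(C)C)cc(O[Si](C(C)C)(C(C)C)C(C)C)c1.FC(F)(F)S(=O)(=O)[N-]S(=O)(=O)C(F)(F)F | intermediate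
20 | ten-membered allyl cation (C10–C1 bond formed; 1S,7R,10R; charge shared by C1′ and the CMe2 terminus), bis(trifluoromethylsulfonyl)imide salt | COC(=O)/C1=C/C[C@H](C(C)(C)O[Si](CC)(CC)CC)CC[C@@](C)(Oc2cc(O[Si](C(C)C)(C(C)C)C(C)C)cc(O[Si](C(C)C)(C(C)C)C(C)C)c2)[C@H](/C=C/[C+](C)C)CC1.FC(F)(F)S(=O)(=O)[N-]S(=O)(=O)C(F)(F)F | intermediate
21 | (1S,7R,10R,1′S)-tricycle: chromane trans-fused at C10–C1 to a cyclodecene; CO2Me on C4 (C3 and C6 cis on C4=C5), 2-methylprop-1-enyl on C1′, OSiEt3 on C11, two OSi(i-Pr)3 groups on the arene | COC(=O)/C1=C/C[C@H](C(C)(C)O[Si](CC)(CC)CC)CC[C@@]2(C)Oc3cc(O[Si](C(C)C)(C(C)C)C(C)C)cc(O[Si](C(C)C)(C(C)C)C(C)C)c3[C@@H](C=C(C)C)[C@@H]2CC1 | intermediate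
22 | as 21 with 2-methylpropyl (isobutyl) on C1′ | COC(=O)/C1=C/C[C@H](C(C)(C)O[Si](CC)(CC)CC)CC[C@@]2(C)Oc3cc(O[Si](C(C)C)(C(C)C)C(C)C)cc(O[Si](C(C)C)(C(C)C)C(C)C)c3[C@@H](CC(C)C)[C@@H]2CC1 | intermediate
23 | as 22 with CH2OH (C15) on C4 | OC/C1=C/C[C@H](C(C)(C)O[Si](CC)(CC)CC)CC[C@@]2(C)Oc3cc(O[Si](C(C)C)(C(C)C)C(C)C)cc(O[Si](C(C)C)(C(C)C)C(C)C)c3[C@@H](CC(C)C)[C@@H]2CC1 | intermediate
24 | methanesulfonate of 23 | CS(=O)(=O)OC/C1=C/C[C@H](C(C)(C)O[Si](CC)(CC)CC)CC[C@@]2(C)Oc3cc(O[Si](C(C)C)(C(C)C)C(C)C)cc(O[Si](C(C)C)(C(C)C)C(C)C)c3[C@@H](CC(C)C)[C@@H]2CC1 | intermediate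
25 | as 22 with CH3 (C15) on C4: tris-silyl ether of the target skeleton without formyl groups | C/C1=C/C[C@H](C(C)(C)O[Si](CC)(CC)CC)CC[C@@]2(C)Oc3cc(O[Si](C(C)C)(C(C)C)C(C)C)cc(O[Si](C(C)C)(C(C)C)C(C)C)c3[C@@H](CC(C)C)[C@@H]2CC1 | intermediate
26 | as 25 with both phenols free (chromane-5,7-diol), OSiEt3 on C11 kept | C/C1=C/C[C@H](C(C)(C)O[Si](CC)(CC)CC)CC[C@@]2(C)Oc3cc(O)cc(O)c3[C@@H](CC(C)C)[C@@H]2CC1 | intermediate
27 | bis(dimethyliminiomethyl) dichloride of 26 (iminium groups on the two free arene carbons) | C/C1=C/C[C@H](C(C)(C)O[Si](CC)(CC)CC)CC[C@@]2(C)Oc3c(C=[N+](C)C)c(O)c(C=[N+](C)C)c(O)c3[C@@H](CC(C)C)[C@@H]2CC1.[Cl-].[Cl-] | intermediate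
28 | C11 triethylsilyl ether of the target | C/C1=C/C[C@H](C(C)(C)O[Si](CC)(CC)CC)CC[C@@]2(C)Oc3c(C=O)c(O)c(C=O)c(O)c3[C@@H](CC(C)C)[C@@H]2CC1 | intermediate
29 | CNP0570248.1: (1S,7R,10R,1′S) diformyl dihydroxy chromane trans-fused at C10–C1 to the cyclodecene, C3 and C6 cis on C4=C5, 2-hydroxypropan-2-yl on C7, isobutyl on C1′ | C/C1=C/C[C@H](C(C)(C)O)CC[C@@]2(C)Oc3c(C=O)c(O)c(C=O)c(O)c3[C@@H](CC(C)C)[C@@H]2CC1 | target

Total step count: 14.
Longest linear sequence: 11 steps (steps 3, 4, 5, 6, 8, 9, 10, 11, 12, 13, 14 from 5 and 6; equally steps 1, 2, 5, 6, 8 to 14 from 1).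

Steps most likely to fail

Step 9. The ten-membered ring closure may be too slow, so that the oxocarbenium ion is consumed by intermolecular alkylation and oligomerisation, and the relay of facial selectivity from C7 may be weak. The fallback uses known reactions only: the two bonds are made between two molecules and the carbocycle is closed afterwards at C4=C5. It sets out from 4 and 11 and comes back at 21. Wittig methylenation of the aldehyde of 4 (Ph3P=CH2, THF, −78 °C) should give the alkenyl ketone F1. KN(SiMe3)2 and PhNTf2 should then give the enol triflate F2, and the coupling of step 8 with 17 the aryl enol ether F3. Olefination of 11 with aqueous formaldehyde and K2CO3 should give the α-methylene ester F4. The intermolecular oxa-Povarov reaction of F3 with the diene of F4 (Tf2NH, CH2Cl2, 0.2 M, −40 °C) should give the chromane F5, from which the isomers at C10 are separated. Ring-closing metathesis of F5 with the second-generation Hoveyda–Grubbs catalyst at high dilution in toluene should then give 21.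

Step 10. Hydrogen-atom transfer to the enoate, or addition of the tertiary radical to it, may cause over-reduction or transannular C–C bond formation. The fallback replaces the direct hydrogenation by hydration and radical deoxygenation, sets out from 21 and comes back at 22. Hydroboration with 9-BBN and oxidation with NaBO3 should hydrate only the electron-rich side-chain alkene in the anti-Markovnikov sense to give the secondary alcohol F6. 1,1′-Thiocarbonyldiimidazole with DMAP should give the imidazolyl thionocarbonate F7, and Barton–McCombie deoxygenation (Bu3SnH, AIBN, toluene, 90 °C) should give 22.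

Step 14. The second formylation may stall after the first formyl group deactivates the arene, and the acidic iminium hydrolysis may ionise the tertiary C–O bonds. The fallback introduces the formyl groups through aryl–lithium species, sets out from 25 and comes back at 29. NBS (CH2Cl2, −40 °C) should brominate both free arene positions to give the dibromide F8. Double bromine–lithium exchange (t-BuLi, Et2O, −95 °C, to suppress silyl migration) and quenching with DMF should give the silyl-protected dialdehyde F9. Bu4NF in THF should remove the three silyl groups to give 29.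

Further compounds
F1 | step 9 | (5R)-5-[2-(triethylsilyloxy)propan-2-yl]oct-7-en-2-one | C=CC[C@H](C(C)(C)O[Si](CC)(CC)CC)CCC(C)=O
F2 | step 9 | (5R)-5-[2-(triethylsilyloxy)propan-2-yl]octa-1,7-dien-2-yl triflate | C=CC[C@H](C(C)(C)O[Si](CC)(CC)CC)CCC(=C)OS(=O)(=O)C(F)(F)F
F3 | step 9 | 3,5-bis(triisopropylsilyloxy)phenyl (5R)-5-[2-(triethylsilyloxy)propan-2-yl]octa-1,7-dien-2-yl ether | C=CC[C@H](C(C)(C)O[Si](CC)(CC)CC)CCC(=C)Oc1cc(O[Si](C(C)C)(C(C)C)C(C)C)cc(O[Si](C(C)C)(C(C)C)C(C)C)c1
F4 | step 9 | methyl (5E)-8-methyl-2-methylidenenona-5,7-dienoate | COC(=O)C(=C)CC/C=C/C=C(C)C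
F5 | step 9 | chromane with all four stereocentres of 21 set, carrying a 2-[2-(triethylsilyloxy)propan-2-yl]pent-4-enyl chain on C10 and a 3-(methoxycarbonyl)but-3-enyl chain on C1 | C=CC[C@H](C(C)(C)O[Si](CC)(CC)CC)CC[C@@]1(C)Oc2cc(O[Si](C(C)C)(C(C)C)C(C)C)cc(O[Si](C(C)C)(C(C)C)C(C)C)c2[C@@H](C=C(C)C)[C@@H]1CCC(=C)C(=O)OC
F6 | step 10 | as 21 with 1-hydroxy-2-methylpropyl on C1′ (mixture at the carbinol carbon) | COC(=O)/C1=C/C[C@H](C(C)(C)O[Si](CC)(CC)CC)CC[C@@]2(C)Oc3cc(O[Si](C(C)C)(C(C)C)C(C)C)cc(O[Si](C(C)C)(C(C)C)C(C)C)c3[C@@H](C(O)C(C)C)[C@@H]2CC1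
F7 | step 10 | O-imidazolylthiocarbonyl derivative of F6 | COC(=O)/C1=C/C[C@H](C(C)(C)O[Si](CC)(CC)CC)CC[C@@]2(C)Oc3cc(O[Si](C(C)C)(C(C)C)C(C)C)cc(O[Si](C(C)C)(C(C)C)C(C)C)c3[C@@H](C(OC(=S)n4ccnc4)C(C)C)[C@@H]2CC1
F8 | step 14 | dibromide of 25 (bromine on both free arene carbons) | C/C1=C/C[C@H](C(C)(C)O[Si](CC)(CC)CC)CC[C@@]2(C)Oc3c(Br)c(O[Si](C(C)C)(C(C)C)C(C)C)c(Br)c(O[Si](C(C)C)(C(C)C)C(C)C)c3[C@@H](CC(C)C)[C@@H]2CC1
F9 | step 14 | tris-silyl ether of the target (two aryl OSi(i-Pr)3, C11 OSiEt3) | C/C1=C/C[C@H](C(C)(C)O[Si](CC)(CC)CC)CC[C@@]2(C)Oc3c(C=O)c(O[Si](C(C)C)(C(C)C)C(C)C)c(C=O)c(O[Si](C(C)C)(C(C)C)C(C)C)c3[C@@H](CC(C)C)[C@@H]2CC1
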